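## Analysis of the target

The target 29 is a daucane-type sesquiterpene diester on a trans-fused bicyclo[5.3.0]dec-8-ene, numbered here so that the five-membered ring holds C1 (the methyl-bearing quaternary fusion carbon), C2 (angelate), C3, C4 (isopropyl carbinol) and C5 (fusion CH), and the seven-membered ring continues through C6 (angelate), C7, C8 (methyl), C9 and C10, with the alkene at C8=C9. Its five stereocentres are (1R,2S,4R,5S,6S): the C1 methyl is α and H5 is β, the C2 oxygen is β, the C4 hydroxyl is α with the isopropyl group β, and the C6 oxygen is cis to H5. Both ester oxygens are therefore 1,3-anti to the tertiary C4 hydroxyl, and the endgame uses this relationship. The sensitive groups are the two (Z)-2-methylbut-2-enoates, which isomerise to tiglates under base, nucleophilic catalysis or heat. The tertiary alcohol is β to both C2 and C6, so at the ketone oxidation level it is a double aldol open to retro-aldol cleavage and dehydration, and the C8=C9 alkene is β,γ to C6 and can move into conjugation once C6 is a carbonyl. The difficulty lies in the quaternary C1 between the C2 and C5 stereocentres, in the trans fusion of a seven-membered ring, and in the C2 oxygen, which is trans to the angular methyl and so needs hydride delivery from the methyl-bearing face. The strategy rests on reading C2, C1 and C5 as the carbonyl, α-carbon and β-carbon of a 2-methylcyclopent-2-enone, so that the C5–C6 and C1–C10 bonds, which lie on opposite faces, can be attached in that order under the direction of an oxygen substituent at C4.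

## Retrosynthetic reasoning

Ester C–O bonds (29 to 28). The two acyl–oxygen bonds are cut first, so the isomerisable Z esters are installed last and never meet base, fluoride or organometallics. The forward step must acylate the two hindered secondary hydroxyls of triol 28 without touching the tertiary one and without Z-to-E isomerisation.

C2–H and C6–H bonds (28 to 27). Both secondary carbinols are taken back to ketones in hydroxy diketone 27. The C4 hydroxyl is 1,3 to both carbonyls, so one hydroxyl-bound hydride reagent can set both centres anti to it. This matters most at C2, where an external hydride would enter opposite the angular methyl and give the wrong epimer.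

Unmasking of C6 and C2 (27 to 24 through 26 and 25). The C6 carbonyl is traced to the spiro-dithiane of 26, and the C2 carbonyl to the secondary alcohol of 25 and its methoxymethyl ether 24. C2 cannot stay a ketone while C4 is one, because two carbonyls flanking C3 would enolise and shut down addition at C4. C2 is therefore carried as a protected alcohol whose configuration is irrelevant.

C4–isopropyl bond (24 to 23). The tertiary carbinol is cut at the bond between C4 and the isopropyl carbon, which gives ketone 23. The forward addition must come from the β face. In the bicycle the α face carries the spiro-dithiane at C6, the C1 methyl and the C2 ether, so the ring is closed first and the isopropyl group is added second. This order also keeps a tertiary alkoxide out of the carbanion ring closure. Ketone 23 comes from silyl ether 21 through alcohol 22.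

C6–C7 bond (21 to 19). The seven-membered ring is opened at C6–C7. C6 is already a dithiane carbon, a latent acyl anion, and C7 is a primary allylic carbon. The Z alkene and the trans arms on C1 and C5 hold the two ends together. The forward step is an intramolecular alkylation of lithiated dithiane 20 by the allylic chloride of 19.

Protecting-group and oxidation-state adjustments (19 to 14 through 17, 16 and 15). The chloride comes from allylic alcohol 17, which comes from bis-silyl ether 16 by selective methanolysis of the primary silyl ether. Compound 16 is the methoxymethyl ether of alcohol 15, the reduction product of ketone 14. The allylic oxygen is carried as a silyl ether and not as a benzyl-type ether, because it is then released by mild acid and no oxidant has to be used beside the oxidisable 2-H dithiane.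

C5–C6 and C1–C10 bonds (14 to 3, 12 and 10). Both arms of the seven-membered ring are removed from the cyclopentanone in one disconnection. This leaves enone 3, 2-lithio-1,3-dithiane 12 (from 1,3-dithiane 11) and Z-allylic bromide 10. Cutting here makes the quaternary centre and the trans C1/C5 relationship in one operation under control of the C4 silyloxy group. A cut at C1–C5 or inside the five-membered ring would leave the quaternary centre to a less biased step.

Enone 3 (to 1 through 2). The bond from C1 to its methyl group is cut back to α-iodoenone 2 and the commercial enantiopure silyloxy enone 1. The stereocentre is bought and no resolution is needed.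

Bromide 10 (to 4 through 9, 8 and 6). The bond from C8 to its methyl group is cut by a syn carbometalation of ynoate 6, which fixes the Z geometry of ester 8 and differentiates the two allylic carbons by oxidation state. Alcohol 9 follows by reduction, and ynoate 6 comes from silyl propargyl ether 4 by acylation.

## Alternatives that were turned down

Alternative 1: Disconnection of C6–C7 and C1–C10 in one annulation. The Cr(CO)5 alkenyl(methoxy)carbene complex A1, whose carbene carbon is C6 and whose cyclopentene double bond is C5=C1, would cyclopropanate the 1,1-disubstituted double bond of isoprene A2. A Cope rearrangement of the cis adduct would then give dienol ether A3.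
- For: the seven-membered ring, the C8 methyl with the C8=C9 alkene, the C6 oxygen and the quaternary C1 arise in one step, with C2 and C4 already in place. On ring construction it is stronger than the chosen route, which needs a separate medium-ring alkylation.
- Against: alkenyl carbene complexes such as A1 are also good dienophiles, so [4+2] addition to A2 competes. The two double bonds of A2 must be told apart. Only the cis adduct rearranges readily, and it must form a quaternary centre from a fully substituted alkene carbon.
- Against: C5 becomes sp2 in A3, so the trans fusion would have to be re-established later under thermodynamic control. Complex A1 needs a multi-step chiral cyclopentenyl precursor and stoichiometric chromium.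
- Comparison: the chosen route gives up the one-step ring formation but sets C1 and C5 kinetically, each relayed from its neighbour.

Alternative 2: Disconnection of C1–C2 and C4–C5, building the five-membered ring onto the seven-membered one. Cu(OTf)2 with a chiral N-heterocyclic carbene ligand would direct the transfer of a vinyl group to the methyl-bearing β-carbon of dienone A4. The resulting enolate would be trapped by isobutyraldehyde A5 to give aldol A6.
- For: it is catalytic-asymmetric and much shorter, and the C6 carbonyl and the C8=C9 alkene are present from the start. On step count and on the source of chirality it is stronger.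
- Against: the skipped alkene of A4 moves easily into conjugation. The aldol trap with A5 has to distinguish vinyl from methyl on the new quaternary carbon to set C5. These groups are of similar size, so the trans fusion is not secured.
- Against: from A6 the five-membered ring still has to be closed between C3 and C4 through a 1,3-dicarbonyl stage, and C2 and C4 must then be set.
- Comparison: the chosen route is longer, but the trans C1/C5 relationship comes from alkylation anti to a bulky neighbouring substituent.

Alternative 3: Disconnection of C1–C5 by ring contraction. The chiral-pool alcohol (R)-terpinen-4-ol A7 would supply C4 with its hydroxyl and isopropyl group. A derived diazoketone A8 would be photolysed in an alcohol so that C1 migrates with retention (Wolff rearrangement), which gives cyclopentane ester A9. The seven-membered ring would then be closed by olefin metathesis.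
- For: the tertiary carbinol comes from A7, so no late addition to a hindered ketone is needed, and metathesis is a dependable ring closure. On both points it is as strong as or stronger than the chosen route.
- Against: reaching A8 from A7 requires oxidation at two ring positions, a stereocontrolled allylation to make the quaternary C1 under only remote control from C4, and diazo transfer to a hindered ketone. C5 is set at ketene capture and is epimerisable in A9. The sequence is linear and long.
- Comparison: the chosen route is convergent and sets C1 and C5 in one step from a purchased stereocentre, at the price of rebuilding C4.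

Key step: step 7

Assumption 1: the hydride reduction of step 8 is taken to occur on the face opposite the C1 methyl group and to give the 2α alcohol drawn for 15 to 25; this centre is provisional and returns to a ketone in step 17, so the C2 epimer would be carried through in the same way.

Assumption 2: compounds 1, 4 and 11 are taken as commercial; monocyclic compounds 13 to 20 are named with cyclopentane locants, bicyclic compounds with the skeleton numbering of the analysis, and "C" numbers in the explanations always mean the skeleton numbering.

## Route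

Step 1
Reactants: 1 (R)-4-(tert-butyldimethylsilyloxy)cyclopent-2-en-1-one
Product: 2 (R)-4-(tert-butyldimethylsilyloxy)-2-iodocyclopent-2-en-1-one
Conditions: I2, pyridine, CH2Cl2, 0 °C to rt
Reagents that add atoms: iodine, II
Why: α-Iodination of an enone by conjugate addition of pyridine, iodination of the resulting enolate and elimination (Baylis–Hillman-type α-halogenation); the C4 stereocentre and the silyl ether are not touched.

Step 2
Reactants: 2 (R)-4-(tert-butyldimethylsilyloxy)-2-iodocyclopent-2-en-1-one
Product: 3 (R)-4-(tert-butyldimethylsilyloxy)-2-methylcyclopent-2-en-1-one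
Conditions: SnMe4, PdCl2(PhCN)2 (5 mol %), AsPh3, CuI, NMP, 80 °C
Reagents that add atoms: tetramethylstannane, C[Sn](C)(C)C
Why: Stille coupling of an α-iodoenone; the neutral conditions spare the base-sensitive γ-silyloxy enone, which would eliminate under the basic conditions of a boron coupling.

Step 3
Reactants: 4 tert-butyldimethyl(prop-2-yn-1-yloxy)silane
Product: 6 methyl 4-(tert-butyldimethylsilyloxy)but-2-ynoate, via lithium acetylide 5 (not isolated)
Conditions: n-BuLi, THF, −78 °C; ClCO2Me, −78 to 0 °C
Reagents that add atoms: methyl chloroformate, COC(=O)Cl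
Why: Deprotonation of a terminal alkyne and C-acylation of the lithium acetylide with a chloroformate.

Step 4
Reactants: 6 methyl 4-(tert-butyldimethylsilyloxy)but-2-ynoate
Product: 8 methyl (Z)-4-(tert-butyldimethylsilyloxy)-3-methylbut-2-enoate, via lithium alkenylcuprate 7 (not isolated)
Conditions: MeLi, CuI, THF, 0 °C; then 6, −78 °C; MeOH, −78 °C; aq NH4Cl
Reagents that add atoms: lithium dimethylcuprate (made in the flask from MeLi and CuI), [Li+].C[Cu-]C
Why: Syn carbocupration of the ynoate puts the new methyl and copper cis, and protonation of alkenylcuprate 7 at −78 °C with retention gives the Z ester in which CH2OSi and CO2Me are cis; the quench is done cold because warming would let the cuprate isomerise through its allenolate.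

Step 5
Reactants: 8 methyl (Z)-4-(tert-butyldimethylsilyloxy)-3-methylbut-2-enoate
Product: 9 (Z)-4-(tert-butyldimethylsilyloxy)-3-methylbut-2-en-1-ol
Conditions: i-Bu2AlH (2.2 equiv), CH2Cl2, −78 °C; aq KNa tartrate
Reagents that add atoms: none
Why: 1,2-Reduction of an enoate to the allylic alcohol with an aluminium hydride; the alkene geometry is not affected and the neutral work-up avoids silyl migration between the two allylic oxygens.

Step 6
Reactants: 9 (Z)-4-(tert-butyldimethylsilyloxy)-3-methylbut-2-en-1-ol
Product: 10 (Z)-1-bromo-4-(tert-butyldimethylsilyloxy)-3-methylbut-2-ene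
Conditions: CBr4, PPh3, CH2Cl2, −20 to 0 °C; used at once
Reagents that add atoms: carbon tetrabromide, BrC(Br)(Br)Br
Why: Appel bromination; SN2 displacement at the primary allylic carbon proceeds without allylic transposition or loss of the Z geometry.

Step 7
Reactants: 3 (R)-4-(tert-butyldimethylsilyloxy)-2-methylcyclopent-2-en-1-one, 11 1,3-dithiane, 10 (Z)-1-bromo-4-(tert-butyldimethylsilyloxy)-3-methylbut-2-ene
Product: 14 (2R,3R,4R)-4-(tert-butyldimethylsilyloxy)-2-[(Z)-4-(tert-butyldimethylsilyloxy)-3-methylbut-2-en-1-yl]-3-(1,3-dithian-2-yl)-2-methylcyclopentan-1-one, via 2-lithio-1,3-dithiane 12 (not isolated), via lithium enolate 13 (not isolated)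
Conditions: 11, n-BuLi, THF, −30 °C; HMPA (2 equiv), −78 °C; 3, −78 °C; then 10 (1.5 equiv), −78 to −30 °C; aq NH4Cl
Reagents that add atoms: none
Why: In THF–HMPA the lithiodithiane 12 is a solvent-separated ion pair and adds to the β-carbon C5 of enone 3 in the conjugate sense instead of at the carbonyl, entering on the face opposite the C4 silyloxy group, which fixes C5. The addition leaves lithium enolate 13 with its double bond between C1 and C2, so the nucleophilic carbon is the methyl-bearing one and no choice between C1 and C3 arises as long as the enolate does not equilibrate. SN2 alkylation by the primary allylic bromide 10 then takes place at C1 on the face opposite the neighbouring dithianyl group and creates the quaternary centre with the side chain trans to C6. The closest known reaction type is the three-component coupling of 4-silyloxycyclopentenones, in which conjugate addition of a stabilised carbanion is followed by in situ alkylation of the enolate with an allylic halide. No ring is closed in this step; it forms the C5–C6 and C1–C10 bonds and the stereocentres C5 and C1, each controlled by the substituent on the adjacent ring carbon. The step needs 1,4 over 1,2 addition, which HMPA secures, and alkylation at carbon before proton transfer to C3, which the reactive bromide in excess and the low temperature secure, since a C3 enolate would expel the C4 silyloxy group. It also needs SN2 over SN2′ attack, which follows from the fully substituted distal alkene carbon of 10. The Z geometry of 10 is kept because the displacement involves no ionisation.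

Step 8
Reactants: 14 (2R,3R,4R)-4-(tert-butyldimethylsilyloxy)-2-[(Z)-4-(tert-butyldimethylsilyloxy)-3-methylbut-2-en-1-yl]-3-(1,3-dithian-2-yl)-2-methylcyclopentan-1-one
Product: 15 (1R,2R,3R,4R)-4-(tert-butyldimethylsilyloxy)-2-[(Z)-4-(tert-butyldimethylsilyloxy)-3-methylbut-2-en-1-yl]-3-(1,3-dithian-2-yl)-2-methylcyclopentan-1-ol
Conditions: LiBH(s-Bu)3, THF, −78 °C; aq NH4Cl
Reagents that add atoms: none
Why: Hydride reduction of the ketone with a bulky, weakly basic borohydride, which should not trigger β-elimination of the silyloxy group; attack is expected on the face opposite the C1 methyl, as at the 17-carbonyl of steroids, giving the alcohol cis to that methyl. The centre only masks C2 and is erased in step 17.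

Step 9
Reactants: 15 (1R,2R,3R,4R)-4-(tert-butyldimethylsilyloxy)-2-[(Z)-4-(tert-butyldimethylsilyloxy)-3-methylbut-2-en-1-yl]-3-(1,3-dithian-2-yl)-2-methylcyclopentan-1-ol
Product: 16 (1R,2R,3R,4R)-4-(tert-butyldimethylsilyloxy)-2-[(Z)-4-(tert-butyldimethylsilyloxy)-3-methylbut-2-en-1-yl]-3-(1,3-dithian-2-yl)-1-(methoxymethoxy)-2-methylcyclopentane
Conditions: MOMCl, i-Pr2NEt, Bu4NI (cat.), CH2Cl2, 0 to 40 °C
Reagents that add atoms: chloromethyl methyl ether, COCCl
Why: O-Alkylation with a small, reactive α-chloro ether, which tolerates the neopentyl position; the acetal survives fluoride, organolithium and organocerium reagents and is orthogonal to both silyl ethers.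

Step 10
Reactants: 16 (1R,2R,3R,4R)-4-(tert-butyldimethylsilyloxy)-2-[(Z)-4-(tert-butyldimethylsilyloxy)-3-methylbut-2-en-1-yl]-3-(1,3-dithian-2-yl)-1-(methoxymethoxy)-2-methylcyclopentane
Product: 17 (1R,2R,3R,4R)-4-(tert-butyldimethylsilyloxy)-3-(1,3-dithian-2-yl)-2-[(Z)-4-hydroxy-3-methylbut-2-en-1-yl]-1-(methoxymethoxy)-2-methylcyclopentane
Conditions: pyridinium p-toluenesulfonate (0.2 equiv), MeOH, 0 °C to rt
Reagents that add atoms: none
Why: Acid-catalysed methanolysis of silyl ethers; the primary allylic ether is cleaved far faster than the secondary C4 ether, and the acetal and dithiane are inert. No oxidant is needed in the presence of the 2-H dithiane.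

Step 11
Reactants: 17 (1R,2R,3R,4R)-4-(tert-butyldimethylsilyloxy)-3-(1,3-dithian-2-yl)-2-[(Z)-4-hydroxy-3-methylbut-2-en-1-yl]-1-(methoxymethoxy)-2-methylcyclopentane
Product: 19 (1R,2R,3R,4R)-4-(tert-butyldimethylsilyloxy)-2-[(Z)-4-chloro-3-methylbut-2-en-1-yl]-3-(1,3-dithian-2-yl)-1-(methoxymethoxy)-2-methylcyclopentane, via allylic mesylate 18 (not isolated)
Conditions: MsCl, 2,4,6-collidine, LiCl, DMF, 0 °C to rt
Reagents that add atoms: lithium chloride, [Li+].[Cl-]
Why: Mesylation of the primary allylic alcohol and SN2 displacement by chloride in a dipolar solvent; position and geometry of the alkene are kept. The chloride is chosen over the bromide because it resists halogen–lithium exchange in step 12.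

Step 12
Reactants: 19 (1R,2R,3R,4R)-4-(tert-butyldimethylsilyloxy)-2-[(Z)-4-chloro-3-methylbut-2-en-1-yl]-3-(1,3-dithian-2-yl)-1-(methoxymethoxy)-2-methylcyclopentane
Product: 21 (1R,2R,4R,5R)-4-(tert-butyldimethylsilyloxy)-2-(methoxymethoxy)-1,8-dimethyl-trans-bicyclo[5.3.0]dec-8-ene-6-spiro-2′-(1,3-dithiane), via lithiated dithiane 20 (not isolated)
Conditions: t-BuLi (1.1 equiv), THF–HMPA (10:1), 0.005 M, −78 °C, then to −20 °C
Reagents that add atoms: none
Why: Deprotonation of the 2-alkyl-1,3-dithiane and intramolecular SN2 alkylation of the lithiodithiane by the primary allylic chloride (Corey–Seebach alkylation, 7-exo-tet); the trans arms on C1 and C5 and the Z alkene hold C6 and C7 together. The SN2′ alternative at C9 would give a strained trans-fused bicyclo[3.3.0]octane, and high dilution suppresses intermolecular alkylation. C6 carries two equivalent sulfur arms and is not a stereocentre.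

Step 13
Reactants: 21 (1R,2R,4R,5R)-4-(tert-butyldimethylsilyloxy)-2-(methoxymethoxy)-1,8-dimethyl-trans-bicyclo[5.3.0]dec-8-ene-6-spiro-2′-(1,3-dithiane)
Product: 22 (1R,2R,4R,5R)-2-(methoxymethoxy)-1,8-dimethyl-trans-bicyclo[5.3.0]dec-8-en-4-ol-6-spiro-2′-(1,3-dithiane)
Conditions: Bu4NF, THF, rt to 40 °C
Reagents that add atoms: none
Why: Fluoride cleavage of the secondary silyl ether; the methoxymethyl ether and the dithiane are unaffected.

Step 14
Reactants: 22 (1R,2R,4R,5R)-2-(methoxymethoxy)-1,8-dimethyl-trans-bicyclo[5.3.0]dec-8-en-4-ol-6-spiro-2′-(1,3-dithiane)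
Product: 23 (1R,2R,5R)-2-(methoxymethoxy)-1,8-dimethyl-trans-bicyclo[5.3.0]dec-8-en-4-one-6-spiro-2′-(1,3-dithiane)
Conditions: Dess–Martin periodinane, NaHCO3, CH2Cl2, 0 °C to rt
Reagents that add atoms: none
Why: Dess–Martin oxidation under anhydrous, buffered conditions, which leave the dithiane alone; the absence of base avoids epimerisation at the fusion carbon C5 and β-elimination of the C2 alkoxy group.

Step 15
Reactants: 23 (1R,2R,5R)-2-(methoxymethoxy)-1,8-dimethyl-trans-bicyclo[5.3.0]dec-8-en-4-one-6-spiro-2′-(1,3-dithiane)
Product: 24 (1R,2R,4R,5R)-4-isopropyl-2-(methoxymethoxy)-1,8-dimethyl-trans-bicyclo[5.3.0]dec-8-en-4-ol-6-spiro-2′-(1,3-dithiane)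
Conditions: CeCl3 (anhydrous), THF, rt; i-PrMgCl, −78 °C; then 23, −78 to −40 °C; aq NH4Cl
Reagents that add atoms: isopropylmagnesium chloride, CC(C)[Mg]Cl
Why: 1,2-Addition of an organocerium reagent, whose low basicity suppresses enolisation and reduction by β-hydride transfer at the hindered ketone. The α face of C4 is blocked by the adjacent spiro-dithiane at C6, the C1 methyl and the C2 ether, so the nucleophile enters from the β face and gives the 4α-hydroxy-4β-isopropyl carbinol.

Step 16
Reactants: 24 (1R,2R,4R,5R)-4-isopropyl-2-(methoxymethoxy)-1,8-dimethyl-trans-bicyclo[5.3.0]dec-8-en-4-ol-6-spiro-2′-(1,3-dithiane)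
Product: 25 (1R,2R,4R,5R)-4-isopropyl-1,8-dimethyl-trans-bicyclo[5.3.0]dec-8-ene-2,4-diol-6-spiro-2′-(1,3-dithiane)
Conditions: Me2BBr, CH2Cl2, −78 °C; then THF, aq NaHCO3
Reagents that add atoms: none
Why: Lewis-acid cleavage of the acetal through the bromomethyl ether, hydrolysed on work-up; at −78 °C the tertiary alcohol (held as its borinate), the dithiane and the alkene should survive, and the C2–O bond is not broken.

Step 17
Reactants: 25 (1R,2R,4R,5R)-4-isopropyl-1,8-dimethyl-trans-bicyclo[5.3.0]dec-8-ene-2,4-diol-6-spiro-2′-(1,3-dithiane)
Product: 26 (1R,4R,5R)-4-hydroxy-4-isopropyl-1,8-dimethyl-trans-bicyclo[5.3.0]dec-8-en-2-one-6-spiro-2′-(1,3-dithiane)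
Conditions: Dess–Martin periodinane, NaHCO3, CH2Cl2, 0 °C
Reagents that add atoms: none
Why: Dess–Martin oxidation of the secondary alcohol beside an inert tertiary one; it removes the provisional C2 centre and gives the β-hydroxy ketone under non-basic conditions that avoid retro-aldol cleavage and dehydration.

Step 18
Reactants: 26 (1R,4R,5R)-4-hydroxy-4-isopropyl-1,8-dimethyl-trans-bicyclo[5.3.0]dec-8-en-2-one-6-spiro-2′-(1,3-dithiane)
Product: 27 (1R,4R,5R)-4-hydroxy-4-isopropyl-1,8-dimethyl-trans-bicyclo[5.3.0]dec-8-ene-2,6-dione
Conditions: PhI(O2CCF3)2, NaHCO3, MeCN–H2O (9:1), 0 °C; used directly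
Reagents that add atoms: water, O
Why: Oxidative hydrolysis of the dithiane: sulfur is oxidised by the iodine reagent, the C–S bond ionises and water adds to give the ketone. The short, buffered reaction is chosen so that the β,γ-alkene does not move into conjugation and the double aldol is not cleaved or dehydrated.

Step 19
Reactants: 27 (1R,4R,5R)-4-hydroxy-4-isopropyl-1,8-dimethyl-trans-bicyclo[5.3.0]dec-8-ene-2,6-dione
Product: 28 (1R,2S,4R,5S,6S)-4-isopropyl-1,8-dimethyl-trans-bicyclo[5.3.0]dec-8-ene-2,4,6-triol
Conditions: Me4NBH(OAc)3 (8 equiv), MeCN–AcOH (1:1), −30 to 0 °C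
Reagents that add atoms: none
Why: Evans–Saksena reduction: the C4 hydroxyl exchanges onto boron and delivers hydride intramolecularly to both β-carbonyls, giving the anti 1,3-diol in each case. C2 is attacked from the α face, the face an external hydride avoids because of the angular methyl. C6 is attacked from the side on which the C4–O bond lies, through a chair-like six-membered transition state, which gives the C6 hydroxyl cis to H5.

Step 20
Reactants: 28 (1R,2S,4R,5S,6S)-4-isopropyl-1,8-dimethyl-trans-bicyclo[5.3.0]dec-8-ene-2,4,6-triol
Product: 29 (1S,3R,3aS,4S,8aR)-3-hydroxy-3-isopropyl-6,8a-dimethyl-1,2,3,3a,4,5,8,8a-octahydroazulene-1,4-diyl bis[(Z)-2-methylbut-2-enoate] (the target)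
Conditions: angelic acid, 2,4,6-trichlorobenzoyl chloride, Et3N, toluene, rt; then 28, toluene, 80 °C
Reagents that add atoms: angelic acid, C/C=C(/C)C(=O)O
Why: Yamaguchi-type acylation with the preformed mixed anhydride and no nucleophilic catalyst, which is the usual way to avoid Z-to-E isomerisation to the tiglate. Only the two secondary hydroxyls react, and since no C–O bond at C2 or C6 is broken their configuration is retained.

## Compound list

1 | (R)-4-(tert-butyldimethylsilyloxy)cyclopent-2-en-1-one | O=C1C=C[C@H](O[Si](C)(C)C(C)(C)C)C1 | starting material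
2 | (R)-4-(tert-butyldimethylsilyloxy)-2-iodocyclopent-2-en-1-one | O=C1C(I)=C[C@H](O[Si](C)(C)C(C)(C)C)C1 | intermediate
3 | (R)-4-(tert-butyldimethylsilyloxy)-2-methylcyclopent-2-en-1-one | CC1=C[C@H](O[Si](C)(C)C(C)(C)C)CC1=O | intermediate
4 | tert-butyldimethyl(prop-2-yn-1-yloxy)silane | C#CCO[Si](C)(C)C(C)(C)C | starting material
5 | [3-(tert-butyldimethylsilyloxy)prop-1-yn-1-yl]lithium | [Li]C#CCO[Si](C)(C)C(C)(C)C | intermediate
6 | methyl 4-(tert-butyldimethylsilyloxy)but-2-ynoate | COC(=O)C#CCO[Si](C)(C)C(C)(C)C | intermediate
7 | lithium alkenyl(methyl)cuprate from syn addition of CH3–Cu to 6 (copper on C2, cis to the new C3 methyl) | COC(=O)/C([Cu-]C)=C(C)\CO[Si](C)(C)C(C)(C)C.[Li+] | intermediate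
8 | methyl (Z)-4-(tert-butyldimethylsilyloxy)-3-methylbut-2-enoate | COC(=O)/C=C(C)\CO[Si](C)(C)C(C)(C)C | intermediate
9 | (Z)-4-(tert-butyldimethylsilyloxy)-3-methylbut-2-en-1-ol | OC/C=C(C)\CO[Si](C)(C)C(C)(C)C | intermediate
10 | (Z)-1-bromo-4-(tert-butyldimethylsilyloxy)-3-methylbut-2-ene | BrC/C=C(C)\CO[Si](C)(C)C(C)(C)C | intermediate
11 | 1,3-dithiane | C1CSCSC1 | starting material
12 | 2-lithio-1,3-dithiane | [Li]C1SCCCS1 | intermediate
13 | lithium (3R,4R)-4-(tert-butyldimethylsilyloxy)-3-(1,3-dithian-2-yl)-2-methylcyclopent-1-en-1-olate | [Li]OC1=C(C)[C@@H](C2SCCCS2)[C@H](O[Si](C)(C)C(C)(C)C)C1 | intermediate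
14 | (2R,3R,4R)-4-(tert-butyldimethylsilyloxy)-2-[(Z)-4-(tert-butyldimethylsilyloxy)-3-methylbut-2-en-1-yl]-3-(1,3-dithian-2-yl)-2-methylcyclopentan-1-one | O=C1C[C@@H](O[Si](C)(C)C(C)(C)C)[C@H](C2SCCCS2)[C@@]1(C)C/C=C(C)\CO[Si](C)(C)C(C)(C)C | intermediate
15 | (1R,2R,3R,4R)-4-(tert-butyldimethylsilyloxy)-2-[(Z)-4-(tert-butyldimethylsilyloxy)-3-methylbut-2-en-1-yl]-3-(1,3-dithian-2-yl)-2-methylcyclopentan-1-ol | O[C@@H]1C[C@@H](O[Si](C)(C)C(C)(C)C)[C@H](C2SCCCS2)[C@@]1(C)C/C=C(C)\CO[Si](C)(C)C(C)(C)C | intermediate
16 | (1R,2R,3R,4R)-4-(tert-butyldimethylsilyloxy)-2-[(Z)-4-(tert-butyldimethylsilyloxy)-3-methylbut-2-en-1-yl]-3-(1,3-dithian-2-yl)-1-(methoxymethoxy)-2-methylcyclopentane | COCO[C@@H]1C[C@@H](O[Si](C)(C)C(C)(C)C)[C@H](C2SCCCS2)[C@@]1(C)C/C=C(C)\CO[Si](C)(C)C(C)(C)C | intermediate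
17 | (1R,2R,3R,4R)-4-(tert-butyldimethylsilyloxy)-3-(1,3-dithian-2-yl)-2-[(Z)-4-hydroxy-3-methylbut-2-en-1-yl]-1-(methoxymethoxy)-2-methylcyclopentane | COCO[C@@H]1C[C@@H](O[Si](C)(C)C(C)(C)C)[C@H](C2SCCCS2)[C@@]1(C)C/C=C(C)\CO | intermediate
18 | methanesulfonate of the primary allylic alcohol 17 | COCO[C@@H]1C[C@@H](O[Si](C)(C)C(C)(C)C)[C@H](C2SCCCS2)[C@@]1(C)C/C=C(C)\COS(C)(=O)=O | intermediate
19 | (1R,2R,3R,4R)-4-(tert-butyldimethylsilyloxy)-2-[(Z)-4-chloro-3-methylbut-2-en-1-yl]-3-(1,3-dithian-2-yl)-1-(methoxymethoxy)-2-methylcyclopentane | COCO[C@@H]1C[C@@H](O[Si](C)(C)C(C)(C)C)[C@H](C2SCCCS2)[C@@]1(C)C/C=C(C)\CCl | intermediate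
20 | 2-lithio-1,3-dithiane derived from 19 (lithium on the dithiane carbon C6) | COCO[C@@H]1C[C@@H](O[Si](C)(C)C(C)(C)C)[C@H](C2([Li])SCCCS2)[C@@]1(C)C/C=C(C)\CCl | intermediate
21 | (1R,2R,4R,5R)-4-(tert-butyldimethylsilyloxy)-2-(methoxymethoxy)-1,8-dimethyl-trans-bicyclo[5.3.0]dec-8-ene-6-spiro-2′-(1,3-dithiane) | C13(SCCCS3)CC(C)=CC[C@@]2(C)[C@H](OCOC)C[C@@H](O[Si](C)(C)C(C)(C)C)[C@H]12 | intermediate
22 | (1R,2R,4R,5R)-2-(methoxymethoxy)-1,8-dimethyl-trans-bicyclo[5.3.0]dec-8-en-4-ol-6-spiro-2′-(1,3-dithiane) | C13(SCCCS3)CC(C)=CC[C@@]2(C)[C@H](OCOC)C[C@@H](O)[C@H]12 | intermediate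
23 | (1R,2R,5R)-2-(methoxymethoxy)-1,8-dimethyl-trans-bicyclo[5.3.0]dec-8-en-4-one-6-spiro-2′-(1,3-dithiane) | C13(SCCCS3)CC(C)=CC[C@@]2(C)[C@H](OCOC)CC(=O)[C@H]12 | intermediate
24 | (1R,2R,4R,5R)-4-isopropyl-2-(methoxymethoxy)-1,8-dimethyl-trans-bicyclo[5.3.0]dec-8-en-4-ol-6-spiro-2′-(1,3-dithiane) | C13(SCCCS3)CC(C)=CC[C@@]2(C)[C@H](OCOC)C[C@@](O)(C(C)C)[C@H]12 | intermediate
25 | (1R,2R,4R,5R)-4-isopropyl-1,8-dimethyl-trans-bicyclo[5.3.0]dec-8-ene-2,4-diol-6-spiro-2′-(1,3-dithiane) | C13(SCCCS3)CC(C)=CC[C@@]2(C)[C@H](O)C[C@@](O)(C(C)C)[C@H]12 | intermediate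
26 | (1R,4R,5R)-4-hydroxy-4-isopropyl-1,8-dimethyl-trans-bicyclo[5.3.0]dec-8-en-2-one-6-spiro-2′-(1,3-dithiane) | C13(SCCCS3)CC(C)=CC[C@@]2(C)C(=O)C[C@@](O)(C(C)C)[C@H]12 | intermediate
27 | (1R,4R,5R)-4-hydroxy-4-isopropyl-1,8-dimethyl-trans-bicyclo[5.3.0]dec-8-ene-2,6-dione | O=C1CC(C)=CC[C@@]2(C)C(=O)C[C@@](O)(C(C)C)[C@H]12 | intermediate
28 | (1R,2S,4R,5S,6S)-4-isopropyl-1,8-dimethyl-trans-bicyclo[5.3.0]dec-8-ene-2,4,6-triol | O[C@H]1CC(C)=CC[C@@]2(C)[C@@H](O)C[C@@](O)(C(C)C)[C@H]12 | intermediate
29 | (1S,3R,3aS,4S,8aR)-3-hydroxy-3-isopropyl-6,8a-dimethyl-1,2,3,3a,4,5,8,8a-octahydroazulene-1,4-diyl bis[(Z)-2-methylbut-2-enoate] | C/C=C(/C)C(=O)O[C@H]1CC(C)=CC[C@@]2(C)[C@@H](OC(=O)/C(C)=C\C)C[C@@](O)(C(C)C)[C@H]12 | target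

## Step count and the least certain steps

Total: 20 steps. Longest linear sequence: 18 steps (steps 3 to 6, then 7 to 20, from 4). The enone branch (steps 1 and 2) joins at step 7.

Step 7 (key step). The most likely failure is proton transfer between enolate 13 and product 14 while the hindered, fully substituted enolate is alkylated slowly. The transposed C3 enolate would then expel the C4 silyloxy group. Carbonyl (1,2) addition of the dithiane anion is the second concern. Fallback: separate the two bond formations. From 3 and 12 the conjugate addition is run as before, but enolate 13 is quenched at −78 °C with Me3SiCl and Et3N to give the trimethylsilyl enol ether of the conjugate adduct F1, isolated free of base and excess dithiane anion. The lithium enolate is then regenerated regiospecifically with MeLi in THF and alkylated with 10 in the presence of HMPA, which returns to 14.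

Step 12. The most likely failure is attack of t-BuLi on the allylic chloride (deprotonation next to chlorine or coupling) before the hindered dithiane proton is removed, followed by intermolecular alkylation. Fallback: generate the carbanion by tin–lithium exchange instead of deprotonation. From alcohol 17, double deprotonation with t-BuLi in THF–HMPA at −78 °C (no electrophilic carbon is present yet) and quenching with Me3SnCl gives, after aqueous work-up, the 2-(trimethylstannyl)dithiane alcohol F2. MsCl, collidine and LiCl convert it into the stannylated allylic chloride F3. MeLi in THF at −78 °C then exchanges tin for lithium much faster than it attacks the chloride, and the resulting lithiodithiane 20 closes to 21.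

Step 15. The most likely failure is enolisation of the hindered ketone (recovered or epimerised material, or β-elimination) or reduction of the carbonyl by β-hydride transfer from the branched nucleophile. Fallback: from 23, add the smaller sp2 nucleophile CH2=C(CH3)MgBr with CeCl3, which cannot act as a hydride donor, to give the isopropenyl carbinol F4. The 1,1-disubstituted alkene is then reduced with diimide (from 2-nitrobenzenesulfonylhydrazide and Et3N) in the presence of the less reactive trisubstituted ring alkene and the sulfur groups, which returns to 24.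

Step 19. The most likely failure is slow exchange of the tertiary hydroxyl onto boron. One carbonyl would then stay unreduced, or the aldol-sensitive diketone would decompose during a long reaction. Fallback: reduce one carbonyl at a time. From 26, the same directed reduction on the robust dithiane gives the 2β,4α-diol F5, and here time and temperature can be raised without risk to a C6 carbonyl. The dithiane is then hydrolysed with PhI(O2CCF3)2 to the dihydroxy ketone F6. The C6 carbonyl is reduced in a second directed step, in which the new C2 hydroxyl lies on the opposite face of the five-membered ring and cannot deliver hydride to C6; this returns to 28.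

Step 20. The most likely failure is incomplete acylation of the neopentyl C2 hydroxyl under catalyst-free conditions, or partial isomerisation to the tiglate if the reaction is forced. Fallback: build the Z alkenes after acylation. From 28, both secondary hydroxyls are acylated with 2-[bis(2,2,2-trifluoroethoxy)phosphoryl]propanoic acid (N,N′-diisopropylcarbodiimide, 4-(dimethylamino)pyridine; no alkene geometry is at stake, so forcing conditions are allowed) to give the bis(phosphonopropionate) F7. A double Still–Gennari olefination with acetaldehyde (KN(SiMe3)2, 18-crown-6, THF, −78 °C, with extra base for the tertiary hydroxyl) then forms both (Z)-2-methylbut-2-enoates and returns to 29.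

## Further compounds

F1 | step 7 | (3R,4R)-4-(tert-butyldimethylsilyloxy)-3-(1,3-dithian-2-yl)-2-methyl-1-(trimethylsilyloxy)cyclopent-1-ene | C[Si](C)(C)OC1=C(C)[C@@H](C2SCCCS2)[C@H](O[Si](C)(C)C(C)(C)C)C1
F2 | step 12 | 2-(trimethylstannyl)-1,3-dithiane analogue of alcohol 17 (tin on the dithiane carbon C6) | COCO[C@@H]1C[C@@H](O[Si](C)(C)C(C)(C)C)[C@H](C2([Sn](C)(C)C)SCCCS2)[C@@]1(C)C/C=C(C)\CO
F3 | step 12 | 2-(trimethylstannyl)-1,3-dithiane analogue of chloride 19 | COCO[C@@H]1C[C@@H](O[Si](C)(C)C(C)(C)C)[C@H](C2([Sn](C)(C)C)SCCCS2)[C@@]1(C)C/C=C(C)\CCl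
F4 | step 15 | (1R,2R,4S,5R)-2-(methoxymethoxy)-1,8-dimethyl-4-(prop-1-en-2-yl)-trans-bicyclo[5.3.0]dec-8-en-4-ol-6-spiro-2′-(1,3-dithiane) | C13(SCCCS3)CC(C)=CC[C@@]2(C)[C@H](OCOC)C[C@@](O)(C(C)=C)[C@H]12
F5 | step 19 | (1R,2S,4R,5R)-4-isopropyl-1,8-dimethyl-trans-bicyclo[5.3.0]dec-8-ene-2,4-diol-6-spiro-2′-(1,3-dithiane) | C13(SCCCS3)CC(C)=CC[C@@]2(C)[C@@H](O)C[C@@](O)(C(C)C)[C@H]12
F6 | step 19 | (1R,2S,4R,5R)-2,4-dihydroxy-4-isopropyl-1,8-dimethyl-trans-bicyclo[5.3.0]dec-8-en-6-one | O=C1CC(C)=CC[C@@]2(C)[C@@H](O)C[C@@](O)(C(C)C)[C@H]12
F7 | step 20 | C2,C6-bis{2-[bis(2,2,2-trifluoroethoxy)phosphoryl]propanoate} of triol 28 (epimers at the two phosphonate-bearing carbons) | CC(C(=O)O[C@H]1CC(C)=CC[C@@]2(C)[C@@H](OC(=O)C(C)P(=O)(OCC(F)(F)F)OCC(F)(F)F)C[C@@](O)(C(C)C)[C@H]12)P(=O)(OCC(F)(F)F)OCC(F)(F)F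
A1 | alternative 1 | pentacarbonyl{methoxy[3-(tert-butyldimethylsilyloxy)-2-methyl-5-isopropyl-5-(triethylsilyloxy)cyclopent-1-en-1-yl]methylidene}chromium | COC(=[Cr](=C=O)(=C=O)(=C=O)(=C=O)=C=O)C1=C(C)[C@H](O[Si](C)(C)C(C)(C)C)C[C@@]1(O[Si](CC)(CC)CC)C(C)C
A2 | alternative 1 | isoprene | C=CC(C)=C
A3 | alternative 1 | bicyclo[5.3.0]deca-5,8-diene with C6 methyl enol ether, C2 tert-butyldimethylsilyl ether, C4 triethylsilyl ether and C4 isopropyl (skeleton numbering) | COC=1CC(C)=CC[C@@]2(C)[C@H](O[Si](C)(C)C(C)(C)C)C[C@@](O[Si](CC)(CC)CC)(C(C)C)C12
A4 | alternative 2 | 3,6-dimethylcyclohepta-2,5-dien-1-one | O=C1C=C(C)CC=C(C)C1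
A5 | alternative 2 | isobutyraldehyde | CC(C)C=O
A6 | alternative 2 | 2-(1-hydroxy-2-methylpropyl)-3,6-dimethyl-3-vinylcyclohept-5-en-1-one | O=C1CC(C)=CC[C@@](C)(C=C)[C@@H]1[C@H](O)C(C)C
A7 | alternative 3 | (R)-terpinen-4-ol | CC1=CC[C@@](O)(C(C)C)CC1
A8 | alternative 3 | 6-allyl-2-diazo-3-isopropyl-6-methyl-5-(tert-butyldimethylsilyloxy)-3-(triethylsilyloxy)cyclohexan-1-one | C=CC[C@@]1(C)[C@H](O[Si](C)(C)C(C)(C)C)C[C@@](O[Si](CC)(CC)CC)(C(C)C)C(=[N+]=[N-])C1=O
A9 | alternative 3 | methyl 2-allyl-2-methyl-5-isopropyl-3-(tert-butyldimethylsilyloxy)-5-(triethylsilyloxy)cyclopentane-1-carboxylate | C=CC[C@@]1(C)[C@H](O[Si](C)(C)C(C)(C)C)C[C@@](O[Si](CC)(CC)CC)(C(C)C)[C@@H]1C(=O)OC
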